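**Early peaks.** At early times the runs show a large left-handed product peak beside a small right-handed one: in alder at 25.0 min, 35 % against 3 %.

| flask | left-handed substrate | right-handed substrate | partner | racemization catalyst | precatalyst | remark | time |
|---|---|---|---|---|---|---|---|
| ash | 0.050 M | 0.050 M | 2.2 equiv | 0.1 mol% | 0.37 mol% | run made earlier |  |
| elm | 0.050 M | 0.050 M | 2.2 equiv | 0.1 mol% | 0.83 mol% | run made earlier |  |
| alder | 0.050 M | 0.050 M | 4.4 equiv | 0.1 mol% | 0.55 mol% | run made earlier |  |
| flask | 0.050 M | 0.050 M | 2.20 equiv | 0.1 mol% | 0.55 mol% |  | 1.5 h |

| run | time / min | left-handed product / % | right-handed product / % |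
|---|---|---|---|
| ash | 8.00 | 3 | 1 |
| ash | 15.0 | 10 | 0 |
| ash | 25.0 | 15 | 1 |
| ash | 40.0 | 23 | 4 |
| ash | 60.0 | 31 | 2 |
| ash | 120 | 43 | 2 |
| elm | 20.0 | 23 | 0 |
| elm | 40.0 | 41 | 2 |
| elm | 50.0 | 44 | 5 |
| elm | 80.0 | 57 | 4 |
| elm | 90.0 | 59 | 8 |
| elm | 120 | 65 | 5 |
| alder | 10.0 | 16 | 5 |
| alder | 25.0 | 35 | 3 |
| alder | 50.0 | 52 | 3 |
| alder | 80.0 | 69 | 8 |
| alder | 120 | 78 | 7 |

(each reading ± 1.5 percentage points)

- free catalyst is single-handed; left-handed substrate and right-handed substrate are mirror images of each other, charged as a racemate, each of them at the stated concentration
- an excess is the difference of the two amounts in percent of their sum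
- an excess is below zero if the other one leads

* left-handed product and right-handed product together, in percent of the left-handed substrate and right-handed substrate charged together, at 1.5 h
* excess of left-handed product over right-handed product in the product at 1.5 h
* whether the exchange between left-handed substrate and right-handed substrate keeps pace with the reaction: how far the product's excess at 1.5 h gets from its value without exchange to its value with instant exchange (above 80 % keeps pace, below 20 % hardly takes part, else lags behind)

**What matters.** The yield moves with the charges. From ash to elm, twice the precatalyst goes with total product at 120 min of 70.0 % instead of 45.0 %. The proportion of the peaks does not visibly follow. Right-handed over left-handed product, summed over each run's readings, is 0.0800 in ash, 0.0830 in elm, and 0.104 in alder, which has twice the partner. The excess, however, is sensitive to this proportion: ash's value would give 85.2 %, alder's 81.2 %. So this is the number to know well.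

**Leak ratio.** Pooling the readings of the three runs gives 0.0904 for the leak ratio, the right-handed product formed per left-handed product, a reading that carries the scatter of the peaks. The product excess is one minus this ratio over one plus it, 83.4 %.

**Alder's test.** Alder's left-handed product of 78 % stands 28 percentage points above the left-handed share of the charge, so at least that much crossed over from right-handed substrate. Yet its last peak ratio, 0.0897, matches the pooled one. The reckoning here therefore puts the flask near 83.4 %, with the exchange keeping pace.

**The forecast.** The forecast gives 50.5 % of product, an excess of 84 % and lags behind, with “Progress is about 60%”, and so parts from this reckoning on pace.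

**The flask.** At 1.5 h the flask gives 54.2 % of product and an excess of 84.0 %, and the exchange keeps pace, at 89 % of the way.

    partner + free catalyst + left-handed substrate → free catalyst + left-handed product (k = 185 L² mol⁻² s⁻¹)
    partner + free catalyst + right-handed substrate → free catalyst + right-handed product (k = 14.8 L² mol⁻² s⁻¹)
    left-handed substrate + racemization catalyst ⇌ right-handed substrate + racemization catalyst, rate k3*[racemization catalyst]*[left-handed substrate] forward; the back reaction follows from the equilibrium constant (k = 30.5 L mol⁻¹ s⁻¹)
    partner + free catalyst → spent catalyst (k = 0.00215 L mol⁻¹ s⁻¹)
    precatalyst ⇌ free catalyst (K = 0.0867, k = 3.59 × 10⁻⁴ s⁻¹)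

Left-handed substrate stands at 22.2 % beside right-handed substrate at 23.6 %. The leak ratio divides the flask's total into 49.7 % left-handed product, and the flask holds 49.9 %. In the neighbour with 0.94 mol% of precatalyst, the total of 67.6 % divides into 62.0 %, and that neighbour holds 61.9 %.

The earlier runs and the new flask are calculated with constants of no real substance, and the scatter is random.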